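**Retrosynthetic overview**
1. The ketone comes from a silyl-protected carbinol, and the aryl ether O–aryl bond is made last from the neopentyl alcohol and 7-bromocoumarin; the coumarin ring is bought.
2. Both carbocycles come from one intramolecular Diels–Alder reaction of an (E,E,E)-trienal: bonds C1–C2 and C4a–C8a form together, so ring B (the cycloadduct ring) and ring A (the tether ring) close in the same step, trans-fused, with four stereocentres set.
3. The trienal comes from a vinyl iodide by Suzuki coupling (propenyl unit), cross-metathesis with methacrolein (enal) and carboalumination/iodination of a terminal alkyne.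
4. The two tether stereocentres (C5 methyl, C6 oxygen) come from (R)-but-3-yn-2-ol by chirality transfer through an allenylstannane that adds to pent-4-enal.

Assumption: compounds 1, 4, 9, 11 and 16 are bought; decalin positions use the naphthalene locants of the names in the compound list (C1 carries the CH2O group, C6 the ring oxygen; ring B = C1–C4, ring A = C5–C8).

**Route**

Step 1
Reactants: 1 (R)-but-3-yn-2-ol
Product: 2 (R)-but-3-yn-2-yl methanesulfonate
Conditions: MsCl, Et3N, CH2Cl2, −78 → 0 °C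
Reagents that add atoms: methanesulfonyl chloride CS(=O)(=O)Cl
Why: O-sulfonylation of the secondary alcohol leaves the C–O bond untouched, so the bought stereocentre is kept.

Step 2
Reactants: 2 (R)-but-3-yn-2-yl methanesulfonate
Product: 3 (aS)-buta-1,2-dien-1-yl(tributyl)stannane
Conditions: Bu3SnH, LiN(iPr)2, THF, 0 °C; CuBr·SMe2, −78 °C; then 2, −78 °C
Reagents that add atoms: tributyltin hydride CCCC[SnH](CCCC)CCCC (turned in the flask into Bu3SnLi [Li][Sn](CCCC)(CCCC)CCCC)
Why: anti SN2′ displacement of the propargylic mesylate by the stannylcopper reagent turns the carbinol stereocentre into the (P)-configured allene axis.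

Step 3
Reactants: 3 (aS)-buta-1,2-dien-1-yl(tributyl)stannane; 4 pent-4-enal
Product: 5 (3R,4R)-3-methyloct-7-en-1-yn-4-ol
Conditions: BF3·OEt2, CH2Cl2, −78 °C; aqueous work-up, chromatography
Reagents that add atoms: none
Why: BF3-promoted anti SE2′ addition of the allenylstannane (Marshall propargylation, open transition state) returns the axis to the C3 methyl stereocentre and sets C4 syn to it; the ratio expected for an unbranched aldehyde is moderate (roughly 4–9:1), and the minor anti epimer is removed by chromatography.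

Step 4
Reactants: 5 (3R,4R)-3-methyloct-7-en-1-yn-4-ol
Product: 6 triethyl{[(3R,4R)-3-methyloct-7-en-1-yn-4-yl]oxy}silane
Conditions: TESCl, imidazole, DMF, 0 °C → rt
Reagents that add atoms: chlorotriethylsilane CC[Si](Cl)(CC)CC
Why: silylation protects the carbinol for the organometallic steps and supplies a bulky equatorial group for the cycloaddition.

Step 5
Reactants: 6 triethyl{[(3R,4R)-3-methyloct-7-en-1-yn-4-yl]oxy}silane
Product: 8 triethyl{[(1E,3R,4R)-1-iodo-2,3-dimethylocta-1,7-dien-4-yl]oxy}silane, via alkenyldimethylalane 7 (not isolated)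
Conditions: Al(CH3)3 (2.5 equiv), (C5H5)2ZrCl2 (25 mol %), CH2Cl2, 0 °C → rt; then I2, THF, −30 °C
Reagents that add atoms: trimethylaluminium C[Al](C)C; iodine [I][I]
Why: Negishi zirconium-catalysed syn-methylalumination of the terminal alkyne (much faster than on the terminal alkene) and iodinolysis with retention give the (E)-trisubstituted vinyl iodide.

Step 6
Reactants: 8 triethyl{[(1E,3R,4R)-1-iodo-2,3-dimethylocta-1,7-dien-4-yl]oxy}silane; 9 methacrolein
Product: 10 (2E,6R,7R,8E)-9-iodo-2,7,8-trimethyl-6-[(triethylsilyl)oxy]nona-2,8-dienal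
Conditions: 9 (5 equiv), (H2IMes)(PCy3)Cl2Ru=CHPh (second-generation Grubbs catalyst, 5 mol %), CH2Cl2, 40 °C
Reagents that add atoms: none
Why: olefin cross-metathesis of the monosubstituted alkene with methacrolein gives the (E)-2-methyl enal, while the hindered iodoalkene does not take part.

Step 7
Reactants: 10 (2E,6R,7R,8E)-9-iodo-2,7,8-trimethyl-6-[(triethylsilyl)oxy]nona-2,8-dienal; 11 4,4,5,5-tetramethyl-2-[(1E)-prop-1-en-1-yl]-1,3,2-dioxaborolane
Product: 12 (2E,6R,7R,8E,10E)-2,7,8-trimethyl-6-[(triethylsilyl)oxy]dodeca-2,8,10-trienal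
Conditions: Pd(PPh3)4 (5 mol %), K3PO4, THF/H2O, 45 °C
Reagents that add atoms: none
Why: Suzuki–Miyaura coupling proceeds with retention at both alkenyl partners and gives the (E,E)-diene with the tether on the outside of the trisubstituted terminus.

Step 8
Reactants: 12 (2E,6R,7R,8E,10E)-2,7,8-trimethyl-6-[(triethylsilyl)oxy]dodeca-2,8,10-trienal
Product: 13 (1R,2R,4aS,5R,6R,8aR)-1,2,4a,5-tetramethyl-6-[(triethylsilyl)oxy]-1,2,4a,5,6,7,8,8a-octahydronaphthalene-1-carbaldehyde
Conditions: Me2AlCl (1.2 equiv), CH2Cl2 (0.01 mol/L), −78 → −20 °C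
Reagents that add atoms: none
Why: Lewis-acid-promoted type 1 intramolecular Diels–Alder reaction through the CHO-endo transition state with a chair tether (OTES and CH3 equatorial) closes both rings trans-fused and sets C1, C2, C4a and C8a, with CHO cis to the C2 methyl and trans to the C4a methyl.

Step 9
Reactants: 13 (1R,2R,4aS,5R,6R,8aR)-1,2,4a,5-tetramethyl-6-[(triethylsilyl)oxy]-1,2,4a,5,6,7,8,8a-octahydronaphthalene-1-carbaldehyde
Product: 14 [(1R,2R,4aS,5R,6R,8aR)-1,2,4a,5-tetramethyl-6-[(triethylsilyl)oxy]-1,2,4a,5,6,7,8,8a-octahydronaphthalen-1-yl]methanol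
Conditions: NaBH4, MeOH, 0 °C
Reagents that add atoms: none
Why: hydride reduction of the non-enolisable neopentyl aldehyde gives the primary alcohol without touching any stereocentre.

Step 10
Reactants: 14 [(1R,2R,4aS,5R,6R,8aR)-1,2,4a,5-tetramethyl-6-[(triethylsilyl)oxy]-1,2,4a,5,6,7,8,8a-octahydronaphthalen-1-yl]methanol
Product: 15 [(1R,2R,4aS,5R,6R,8aR)-1,2,4a,5-tetramethyl-6-[(triethylsilyl)oxy]decahydronaphthalen-1-yl]methanol
Conditions: H2 (1 atm), Pd/C, EtOAc, rt
Reagents that add atoms: none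
Why: heterogeneous hydrogenation saturates the only C=C bond before the coumarin, whose own C=C would be at risk, is attached; no stereocentre is formed.

Step 11
Reactants: 15 [(1R,2R,4aS,5R,6R,8aR)-1,2,4a,5-tetramethyl-6-[(triethylsilyl)oxy]decahydronaphthalen-1-yl]methanol; 16 7-bromo-2H-chromen-2-one
Product: 17 7-{[(1R,2R,4aS,5R,6R,8aR)-1,2,4a,5-tetramethyl-6-[(triethylsilyl)oxy]decahydronaphthalen-1-yl]methoxy}-2H-chromen-2-one
Conditions: [Pd(C3H5)Cl]2 (2 mol %), RockPhos (6 mol %), Cs2CO3, 16 (1.5 equiv), toluene, 90 °C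
Reagents that add atoms: none
Why: palladium-catalysed C–O cross-coupling (Buchwald–Hartwig type) makes the ether at the aryl carbon, so no SN2 reaction is needed at the neopentyl CH2, and the electron-poor aryl bromide favours reductive elimination.

Step 12
Reactants: 17 7-{[(1R,2R,4aS,5R,6R,8aR)-1,2,4a,5-tetramethyl-6-[(triethylsilyl)oxy]decahydronaphthalen-1-yl]methoxy}-2H-chromen-2-one
Product: 19 7-{[(1R,2R,4aS,5R,8aR)-1,2,4a,5-tetramethyl-6-oxodecahydronaphthalen-1-yl]methoxy}-2H-chromen-2-one, via secondary alcohol 18 (not isolated)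
Conditions: CrO3, H2SO4, H2O (Jones reagent), acetone, 0 °C → rt
Reagents that add atoms: none
Why: the acid-labile TES ether is cleaved in the medium and the freed alcohol undergoes Jones oxidation; the C5 methyl next to the new ketone is already equatorial, the thermodynamically preferred configuration.

**Compound list**
1 | (R)-but-3-yn-2-ol | C#C[C@@H](C)O | starting material
2 | (R)-but-3-yn-2-yl methanesulfonate | C#C[C@@H](C)OS(C)(=O)=O | intermediate
3 | (aS)-buta-1,2-dien-1-yl(tributyl)stannane | CCCC[Sn](CCCC)(CCCC)[CH]=[C@@]=[CH]C | intermediate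
4 | pent-4-enal | C=CCCC=O | starting material
5 | (3R,4R)-3-methyloct-7-en-1-yn-4-ol | C#C[C@@H](C)[C@H](O)CCC=C | intermediate
6 | triethyl{[(3R,4R)-3-methyloct-7-en-1-yn-4-yl]oxy}silane | C#C[C@@H](C)[C@H](O[Si](CC)(CC)CC)CCC=C | intermediate
7 | dimethyl{(1E,3R,4R)-2,3-dimethyl-4-[(triethylsilyl)oxy]octa-1,7-dien-1-yl}alumane | C[Al](C)/C=C(\C)[C@@H](C)[C@H](O[Si](CC)(CC)CC)CCC=C | intermediate
8 | triethyl{[(1E,3R,4R)-1-iodo-2,3-dimethylocta-1,7-dien-4-yl]oxy}silane | I/C=C(\C)[C@@H](C)[C@H](O[Si](CC)(CC)CC)CCC=C | intermediate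
9 | methacrolein (2-methylprop-2-enal) | CC(=C)C=O | starting material
10 | (2E,6R,7R,8E)-9-iodo-2,7,8-trimethyl-6-[(triethylsilyl)oxy]nona-2,8-dienal | I/C=C(\C)[C@@H](C)[C@H](O[Si](CC)(CC)CC)CC/C=C(\C)C=O | intermediate
11 | 4,4,5,5-tetramethyl-2-[(1E)-prop-1-en-1-yl]-1,3,2-dioxaborolane | C/C=C/B1OC(C)(C)C(C)(C)O1 | starting material
12 | (2E,6R,7R,8E,10E)-2,7,8-trimethyl-6-[(triethylsilyl)oxy]dodeca-2,8,10-trienal | C/C=C/C=C(\C)[C@@H](C)[C@H](O[Si](CC)(CC)CC)CC/C=C(\C)C=O | intermediate
13 | (1R,2R,4aS,5R,6R,8aR)-1,2,4a,5-tetramethyl-6-[(triethylsilyl)oxy]-1,2,4a,5,6,7,8,8a-octahydronaphthalene-1-carbaldehyde | C[C@@H]1C=C[C@@]2(C)[C@@H](CC[C@@H](O[Si](CC)(CC)CC)[C@@H]2C)[C@]1(C)C=O | intermediate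
14 | [(1R,2R,4aS,5R,6R,8aR)-1,2,4a,5-tetramethyl-6-[(triethylsilyl)oxy]-1,2,4a,5,6,7,8,8a-octahydronaphthalen-1-yl]methanol | C[C@@H]1C=C[C@@]2(C)[C@@H](CC[C@@H](O[Si](CC)(CC)CC)[C@@H]2C)[C@]1(C)CO | intermediate
15 | [(1R,2R,4aS,5R,6R,8aR)-1,2,4a,5-tetramethyl-6-[(triethylsilyl)oxy]decahydronaphthalen-1-yl]methanol | C[C@@H]1CC[C@@]2(C)[C@@H](CC[C@@H](O[Si](CC)(CC)CC)[C@@H]2C)[C@]1(C)CO | intermediate
16 | 7-bromo-2H-chromen-2-one | O=c1ccc2ccc(Br)cc2o1 | starting material
17 | 7-{[(1R,2R,4aS,5R,6R,8aR)-1,2,4a,5-tetramethyl-6-[(triethylsilyl)oxy]decahydronaphthalen-1-yl]methoxy}-2H-chromen-2-one | C[C@@H]1CC[C@@]2(C)[C@@H](CC[C@@H](O[Si](CC)(CC)CC)[C@@H]2C)[C@]1(C)COc1ccc2ccc(=O)oc2c1 | intermediate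
18 | 7-{[(1R,2R,4aS,5R,6R,8aR)-6-hydroxy-1,2,4a,5-tetramethyldecahydronaphthalen-1-yl]methoxy}-2H-chromen-2-one | C[C@@H]1CC[C@@]2(C)[C@@H](CC[C@@H](O)[C@@H]2C)[C@]1(C)COc1ccc2ccc(=O)oc2c1 | intermediate
19 | 7-{[(1R,2R,4aS,5R,8aR)-1,2,4a,5-tetramethyl-6-oxodecahydronaphthalen-1-yl]methoxy}-2H-chromen-2-one | C[C@@H]1CC[C@@]2(C)[C@@H](CCC(=O)[C@@H]2C)[C@]1(C)COc1ccc2ccc(=O)oc2c1 | target

**Totals**
Total step count: 12. Longest linear sequence: 12 steps (1 → 19); 4, 9, 11 and 16 enter as bought reagents.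

**Steps most likely to fail**

Step 8 (intramolecular Diels–Alder). The diene terminus that becomes the quaternary ring-fusion carbon carries an inside methyl group, so the cycloaddition may be slow or the Lewis acid may damage the diene. The fallback sets out from 12 and changes the dienophile to a cation. Acetalisation with 1,2-bis(trimethylsilyloxy)ethane and catalytic TMSOTf at −78 °C gives triethyl{[(2E,4E,6R,7R,10E)-11-(1,3-dioxolan-2-yl)-5,6-dimethyldodeca-2,4,10-trien-7-yl]oxy}silane F1. Catalytic TfOH (−78 → −20 °C) ionises it to an alkoxyallyl cation that closes in a cationic (Gassman-type) intramolecular [4+2] reaction to 2-{(1R,2R,4aS,5R,6R,8aR)-1,2,4a,5-tetramethyl-6-[(triethylsilyl)oxy]-1,2,4a,5,6,7,8,8a-octahydronaphthalen-1-yl}-1,3-dioxolane F2. PPTS in wet acetone then returns to the route at aldehyde 13.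

Step 11 (C–O coupling). The hindered alkoxide may bind poorly to palladium, or base may open the lactone. The fallback sets out from 15 and forms the O–CH2 bond instead of the O–aryl bond: Mitsunobu etherification with 7-hydroxy-2H-chromen-2-one (PPh3, DIAD, toluene, 80 °C, or (cyanomethylene)tributylphosphorane at 110 °C) gives 17 directly. This SN2 reaction at a neopentyl carbon is itself slow. It makes no new compound (F0).

Step 3 (allenylstannane addition). The syn:anti ratio with an unbranched aldehyde may be low. The fallback sets out from 3 and 4 and sets the carbinol configuration by inversion instead of by addition selectivity. The anti epimer (3R,4S)-3-methyloct-7-en-1-yn-4-ol F3 is separated and inverted in a Mitsunobu reaction with 4-nitrobenzoic acid (PPh3, DIAD, THF) to (3R,4R)-3-methyloct-7-en-1-yn-4-yl 4-nitrobenzoate F4. Methanolysis (K2CO3, MeOH) returns to the route at 5.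

**Further compounds**
F1 | step 8 | triethyl{[(2E,4E,6R,7R,10E)-11-(1,3-dioxolan-2-yl)-5,6-dimethyldodeca-2,4,10-trien-7-yl]oxy}silane | C/C=C/C=C(\C)[C@@H](C)[C@H](O[Si](CC)(CC)CC)CC/C=C(\C)C1OCCO1
F2 | step 8 | 2-{(1R,2R,4aS,5R,6R,8aR)-1,2,4a,5-tetramethyl-6-[(triethylsilyl)oxy]-1,2,4a,5,6,7,8,8a-octahydronaphthalen-1-yl}-1,3-dioxolane | C[C@@H]1C=C[C@@]2(C)[C@@H](CC[C@@H](O[Si](CC)(CC)CC)[C@@H]2C)[C@]1(C)C1OCCO1
F0 | step 11 | none | none
F3 | step 3 | (3R,4S)-3-methyloct-7-en-1-yn-4-ol | C#C[C@@H](C)[C@@H](O)CCC=C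
F4 | step 3 | (3R,4R)-3-methyloct-7-en-1-yn-4-yl 4-nitrobenzoate | C#C[C@@H](C)[C@H](OC(=O)c1ccc(cc1)[N+](=O)[O-])CCC=C
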